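The pyranone is built last, on a ring derived from a furan. Its atoms C2', C3', C4' and C5', with the Z C3'=C4' bond, already exist as the masked (Z)-4-oxobut-2-enoic acid of a hydroxybutenolide carried on C1 of the dihydronaphthalene. The key step adds only C6', its ester and the ring oxygen O1': olefination of the open aldehyde with a 2-silyloxyphosphonoacetate, then acid-induced desilylation and enol lactonisation, in one flask. The precursor is the 6,7-dimethoxy-1H-naphthalene-2,2,3-triester bearing the hydroxybutenolide at C1; its C1 centre comes from a rhodium-catalysed asymmetric furyl addition, and quaternary C2 is unmasked only in the final decarboxylation.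

Key step: step 8

Assumption: the (S)-BINAP–rhodium catalyst is taken to add the furyl group to the alpha-si face of the (E)-acrylate, as is usual for this ligand with (E)-configured acceptors; should the sense be opposite, the (R)-ligand is used.

Step 1
Reactants: 1 2-bromo-4,5-dimethoxybenzaldehyde
Product: 2 2-(2-bromo-4,5-dimethoxyphenyl)-1,3-dioxolane
Conditions: ethylene glycol (3 equiv), p-TsOH·H2O (2 mol %), toluene, reflux, Dean–Stark
Reagents that add atoms: ethylene glycol, OCCO
Why: Acid-catalysed acetalisation with azeotropic removal of water masks the aldehyde, which must survive the enolate chemistry of step 4 and must not trap the rhodium enolate of step 3; no stereocentre is formed.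

Step 2
Reactants: 2 2-(2-bromo-4,5-dimethoxyphenyl)-1,3-dioxolane, 3 ethyl acrylate
Product: 4 ethyl (2E)-3-[2-(1,3-dioxolan-2-yl)-4,5-dimethoxyphenyl]prop-2-enoate
Conditions: Pd(OAc)2 (3 mol %), P(o-tol)3 (6 mol %), Et3N (2 equiv), DMF, 100 °C
Reagents that add atoms: ethyl acrylate, C=CC(=O)OCC
Why: Mizoroki–Heck reaction of the aryl bromide with the acrylate, in which syn carbopalladation and syn beta-hydride elimination should give the (E)-cinnamate only, the dioxolane being inert to the basic conditions.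

Step 3
Reactants: 4 ethyl (2E)-3-[2-(1,3-dioxolan-2-yl)-4,5-dimethoxyphenyl]prop-2-enoate, 5 furan-3-ylboronic acid
Product: 6 ethyl (3S)-3-[2-(1,3-dioxolan-2-yl)-4,5-dimethoxyphenyl]-3-(furan-3-yl)propanoate
Conditions: [RhCl(C2H4)2]2 (1.5 mol %), (S)-BINAP (3.3 mol %), KOH (0.2 equiv), 5 (3 equiv), dioxane/H2O (10:1), 60 °C
Reagents that add atoms: furan-3-ylboronic acid, OB(O)c1ccoc1
Why: Hayashi–Miyaura rhodium-catalysed asymmetric 1,4-addition, in which the furyl–rhodium–(S)-BINAP species formed by transmetalation should insert the (E)-acrylate on its alpha-si face and the resulting rhodium enolate is protonated by water, setting the benzylic centre (later C1) as S while acetal and ester are untouched.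

Step 4
Reactants: 6 ethyl (3S)-3-[2-(1,3-dioxolan-2-yl)-4,5-dimethoxyphenyl]-3-(furan-3-yl)propanoate, 7 ethyl chloroformate, 8 ethyl bromoacetate
Product: 10 triethyl (3S)-3-[2-(1,3-dioxolan-2-yl)-4,5-dimethoxyphenyl]-3-(furan-3-yl)propane-1,2,2-tricarboxylate, via furyl aryl malonate 9 (not isolated)
Conditions: LiN(iPr)2 (commercial solution, 2.1 equiv), THF, −78 °C; ClCO2Et (1.05 equiv), −78 → −20 °C; then BrCH2CO2Et (1.5 equiv), DMPU, −20 °C → rt
Reagents that add atoms: ethyl chloroformate, CCOC(=O)Cl; ethyl bromoacetate, CCOC(=O)CBr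
Why: Enolate C-acylation followed by SN2 alkylation, in which two equivalents of amide base form the ester enolate and then hold the new malonate as its lithium enolate, which the bromoacetate alkylates in the same flask to give the quaternary carbon (later C2), the benzylic stereocentre having no acidic hydrogen.

Step 5
Reactants: 10 triethyl (3S)-3-[2-(1,3-dioxolan-2-yl)-4,5-dimethoxyphenyl]-3-(furan-3-yl)propane-1,2,2-tricarboxylate
Product: 11 triethyl (3S)-3-(2-formyl-4,5-dimethoxyphenyl)-3-(furan-3-yl)propane-1,2,2-tricarboxylate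
Conditions: p-TsOH·H2O (10 mol %), acetone/H2O (10:1), rt
Reagents that add atoms: water, O
Why: Acid-catalysed acetal hydrolysis frees the electron-rich aryl aldehyde under conditions mild enough for the furan and the three esters.

Step 6
Reactants: 11 triethyl (3S)-3-(2-formyl-4,5-dimethoxyphenyl)-3-(furan-3-yl)propane-1,2,2-tricarboxylate
Product: 12 triethyl (1S)-1-(furan-3-yl)-6,7-dimethoxy-1H-naphthalene-2,2,3-tricarboxylate (a 1,2-dihydronaphthalene)
Conditions: NaOEt (0.3 equiv), EtOH, 3 Å molecular sieves, 0 °C → rt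
Reagents that add atoms: none
Why: Intramolecular aldol condensation of Claisen–Schmidt type, in which the enolate of the CH2CO2Et arm adds to the ortho aldehyde (6-enolexo-exo-trig) and E1cB loss of hydroxide gives the C3=C4 bond conjugated with arene and ester, while C1–H, flanked only by aryl, furyl and a quaternary carbon, is not acidic.

Step 7
Reactants: 12 triethyl (1S)-1-(furan-3-yl)-6,7-dimethoxy-1H-naphthalene-2,2,3-tricarboxylate
Product: 14 triethyl (1S)-1-(2-hydroxy-5-oxo-2,5-dihydrofuran-3-yl)-6,7-dimethoxy-1H-naphthalene-2,2,3-tricarboxylate (hemiacetal carbon as a mixture), via furan endoperoxide 13 (not isolated)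
Conditions: O2, visible light, tetraphenylporphyrin (1 mol %), iPr2NEt (5 equiv), CH2Cl2, −78 °C, then rt
Reagents that add atoms: dioxygen, O=O
Why: Furan photo-oxygenation, in which [4+2] addition of singlet oxygen gives the 2,5-endoperoxide and the hindered amine removes the less hindered hydrogen at former furan C5 (Kornblum–DeLaMare fragmentation), so that the lactone carbonyl forms at C5 and the hemiacetal at C2 beside the substituent, with C1 unchanged.

Step 8
Reactants: 14 triethyl (1S)-1-(2-hydroxy-5-oxo-2,5-dihydrofuran-3-yl)-6,7-dimethoxy-1H-naphthalene-2,2,3-tricarboxylate, 15 methyl 2-[(tert-butyldimethylsilyl)oxy]-2-(dimethoxyphosphoryl)acetate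
Product: 18 triethyl (1R)-1-[6-(methoxycarbonyl)-2-oxo-2H-pyran-4-yl]-6,7-dimethoxy-1H-naphthalene-2,2,3-tricarboxylate, via silyloxydiene acid 16 (not isolated), via keto acid 17 (not isolated)
Conditions: 15 (2.2 equiv), LiN(SiMe3)2 (2.1 equiv), THF, −78 °C; 14, −78 → 0 °C; then CF3CO2H (excess), (CF3CO)2O (1.5 equiv), CH2Cl2, 0 °C → rt
Reagents that add atoms: methyl 2-[(tert-butyldimethylsilyl)oxy]-2-(dimethoxyphosphoryl)acetate, COC(=O)C(O[Si](C)(C)C(C)(C)C)P(=O)(OC)OC
Why: The first equivalent of the phosphonate anion removes the lactol proton and opens the ring to the lithium (Z)-4-oxobut-2-enoate, in which C1–H is no longer conjugated to an acceptor carbonyl, and the second equivalent olefinates the aldehyde carbon C5' (Horner–Wadsworth–Emmons) to the 2-silyloxy dienoate, creating C5'=C6'. Trifluoroacetic acid then cleaves the silyl enol ether to the 2-oxo ester, whose enol oxygen is acylated by the Z-disposed carboxyl group, activated as its mixed trifluoroacetic anhydride, so that the O1'–C2' bond forms by 6-exo-trig closure and the aromatic 2-pyranone results. The closest known reaction types are the Wittig and Horner–Wadsworth–Emmons olefination of gamma-hydroxybutenolides through their open aldehyde form and the acid-induced cyclisation of 2-oxohex-4-enedioic acid derivatives to 2-pyranone-6-carboxylates. No stereocentre is created. The step needs the Z geometry of C3'=C4', which the butenolide ring supplies and the carboxylate should keep, and retention at C1, which is secured because no base stronger than the stabilised phosphonate anion is present, that anion reacts first at the acidic O–H, and C2 carries no hydrogen.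

Step 9
Reactants: 18 triethyl (1R)-1-[6-(methoxycarbonyl)-2-oxo-2H-pyran-4-yl]-6,7-dimethoxy-1H-naphthalene-2,2,3-tricarboxylate
Product: 20 (1R,2S)-1-(6-carboxy-2-oxo-2H-pyran-4-yl)-6,7-dimethoxy-1,2-dihydronaphthalene-2,3-dicarboxylic acid, via geminal diacid 19 (not isolated)
Conditions: 6 M HCl/AcOH (1:1), degassed, N2, 100 °C
Reagents that add atoms: water, O
Why: Acid-catalysed ester hydrolysis frees the malonic acid, which decarboxylates through its cyclic six-membered transition state, and the new C2–H, alpha to a carboxyl and allylic to the styrene, should equilibrate through the conjugated dienol in the hot acid to the trans acid, in which the C1 pyranonyl and C2 carboxyl groups are both pseudo-axial and free of strain with the C3 carboxyl and the peri hydrogen, so that C2 is set S under thermodynamic control from C1.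

Step 10
Reactants: 20 (1R,2S)-1-(6-carboxy-2-oxo-2H-pyran-4-yl)-6,7-dimethoxy-1,2-dihydronaphthalene-2,3-dicarboxylic acid
Product: 21 (1R,2S)-1-(6-carboxy-2-oxo-2H-pyran-4-yl)-6,7-dihydroxy-1,2-dihydronaphthalene-2,3-dicarboxylic acid (CNP0195322.1)
Conditions: BBr3 (8 equiv), CH2Cl2, −78 °C → rt; then H2O
Reagents that add atoms: none
Why: Boron tribromide demethylation of the aryl methyl ethers (Lewis acid complexation, then SN2 attack of bromide at methyl) frees the catechol, while the carboxylic acids, the pyranone lactone and both stereocentres are not affected by the non-basic conditions.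

Compound list
1 | 2-bromo-4,5-dimethoxybenzaldehyde | COc1cc(Br)c(C=O)cc1OC | starting material
2 | 2-(2-bromo-4,5-dimethoxyphenyl)-1,3-dioxolane | COc1cc(Br)c(cc1OC)C1OCCO1 | intermediate
3 | ethyl acrylate | C=CC(=O)OCC | starting material
4 | ethyl (2E)-3-[2-(1,3-dioxolan-2-yl)-4,5-dimethoxyphenyl]prop-2-enoate | CCOC(=O)/C=C/c1cc(OC)c(OC)cc1C1OCCO1 | intermediate
5 | furan-3-ylboronic acid | OB(O)c1ccoc1 | starting material
6 | ethyl (3S)-3-[2-(1,3-dioxolan-2-yl)-4,5-dimethoxyphenyl]-3-(furan-3-yl)propanoate | COc1cc(C2OCCO2)c(cc1OC)[C@@H](c1ccoc1)CC(=O)OCC | intermediate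
7 | ethyl chloroformate | CCOC(=O)Cl | starting material
8 | ethyl bromoacetate | CCOC(=O)CBr | starting material
9 | diethyl 2-{(S)-[2-(1,3-dioxolan-2-yl)-4,5-dimethoxyphenyl](furan-3-yl)methyl}propanedioate (present as its lithium enolate) | COc1cc(C2OCCO2)c(cc1OC)[C@@H](c1ccoc1)C(C(=O)OCC)C(=O)OCC | intermediate
10 | triethyl (3S)-3-[2-(1,3-dioxolan-2-yl)-4,5-dimethoxyphenyl]-3-(furan-3-yl)propane-1,2,2-tricarboxylate | COc1cc(C2OCCO2)c(cc1OC)[C@@H](c1ccoc1)C(CC(=O)OCC)(C(=O)OCC)C(=O)OCC | intermediate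
11 | triethyl (3S)-3-(2-formyl-4,5-dimethoxyphenyl)-3-(furan-3-yl)propane-1,2,2-tricarboxylate | COc1cc(C=O)c(cc1OC)[C@@H](c1ccoc1)C(CC(=O)OCC)(C(=O)OCC)C(=O)OCC | intermediate
12 | triethyl (1S)-1-(furan-3-yl)-6,7-dimethoxy-1H-naphthalene-2,2,3-tricarboxylate | CCOC(=O)C1=Cc2cc(OC)c(OC)cc2[C@@H](c2ccoc2)C1(C(=O)OCC)C(=O)OCC | intermediate
13 | triethyl (1S)-6,7-dimethoxy-1-(2,3,7-trioxabicyclo[2.2.1]hept-5-en-5-yl)-1H-naphthalene-2,2,3-tricarboxylate (furan endoperoxide, bridgeheads as a mixture) | CCOC(=O)C1=Cc2cc(OC)c(OC)cc2[C@@H](C2=CC3OOC2O3)C1(C(=O)OCC)C(=O)OCC | intermediate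
14 | triethyl (1S)-1-(2-hydroxy-5-oxo-2,5-dihydrofuran-3-yl)-6,7-dimethoxy-1H-naphthalene-2,2,3-tricarboxylate (hemiacetal carbon as a mixture) | CCOC(=O)C1=Cc2cc(OC)c(OC)cc2[C@@H](C2=CC(=O)OC2O)C1(C(=O)OCC)C(=O)OCC | intermediate
15 | methyl 2-[(tert-butyldimethylsilyl)oxy]-2-(dimethoxyphosphoryl)acetate | COC(=O)C(O[Si](C)(C)C(C)(C)C)P(=O)(OC)OC | starting material
16 | (2Z)-5-[(tert-butyldimethylsilyl)oxy]-6-methoxy-6-oxo-3-[(1R)-2,2,3-tris(ethoxycarbonyl)-6,7-dimethoxy-1,2-dihydronaphthalen-1-yl]hexa-2,4-dienoic acid (C4=C5 geometry as a mixture; formed as its lithium salt) | CCOC(=O)C1=Cc2cc(OC)c(OC)cc2[C@@H](C(=C/C(=O)O)/C=C(O[Si](C)(C)C(C)(C)C)C(=O)OC)C1(C(=O)OCC)C(=O)OCC | intermediate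
17 | (2E)-6-methoxy-5,6-dioxo-3-[(1R)-2,2,3-tris(ethoxycarbonyl)-6,7-dimethoxy-1,2-dihydronaphthalen-1-yl]hex-2-enoic acid (carboxyl cis to the CH2 chain; in equilibrium with its 5-enol) | CCOC(=O)C1=Cc2cc(OC)c(OC)cc2[C@@H](C(=C/C(=O)O)/CC(=O)C(=O)OC)C1(C(=O)OCC)C(=O)OCC | intermediate
18 | triethyl (1R)-1-[6-(methoxycarbonyl)-2-oxo-2H-pyran-4-yl]-6,7-dimethoxy-1H-naphthalene-2,2,3-tricarboxylate | CCOC(=O)C1=Cc2cc(OC)c(OC)cc2[C@@H](c2cc(C(=O)OC)oc(=O)c2)C1(C(=O)OCC)C(=O)OCC | intermediate
19 | (1R)-1-(6-carboxy-2-oxo-2H-pyran-4-yl)-6,7-dimethoxy-1H-naphthalene-2,2,3-tricarboxylic acid | O=C(O)C1=Cc2cc(OC)c(OC)cc2[C@@H](c2cc(C(=O)O)oc(=O)c2)C1(C(=O)O)C(=O)O | intermediate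
20 | (1R,2S)-1-(6-carboxy-2-oxo-2H-pyran-4-yl)-6,7-dimethoxy-1,2-dihydronaphthalene-2,3-dicarboxylic acid | O=C(O)C1=Cc2cc(OC)c(OC)cc2[C@@H](c2cc(C(=O)O)oc(=O)c2)[C@@H]1C(=O)O | intermediate
21 | (1R,2S)-1-(6-carboxy-2-oxo-2H-pyran-4-yl)-6,7-dihydroxy-1,2-dihydronaphthalene-2,3-dicarboxylic acid | O=C(O)C1=Cc2cc(O)c(O)cc2[C@@H](c2cc(C(=O)O)oc(=O)c2)[C@@H]1C(=O)O | target

Total step count: 10. Longest linear sequence: 10 steps (1 to 21).

Steps most likely to fail

Step 8. The hindered, alpha-branched aldehyde may be released too slowly from the lactolate, so that proton transfer quenches the phosphonate anion. The C3'=C4' bond of the open carboxylate may isomerise from Z to E, after which ring closure is impossible. Configuration at C1 may be lost if base meets the closed butenolide before it opens. The fallback sets out from 14 and returns at 18, with each stage isolated and no carboxylate dianion. Trimethylsilyldiazomethane (toluene/MeOH, 0 °C) opens and caps the lactol as the open-chain ester aldehyde triethyl (1S)-1-[(2Z)-4-methoxy-1,4-dioxobut-2-en-2-yl]-6,7-dimethoxy-1H-naphthalene-2,2,3-tricarboxylate F1. One equivalent of the lithiated phosphonate 15 (THF, −78 °C) should then give the silyloxy diene diester triethyl (1R)-1-[(2Z)-5-[(tert-butyldimethylsilyl)oxy]-1,6-dimethoxy-1,6-dioxohexa-2,4-dien-3-yl]-6,7-dimethoxy-1H-naphthalene-2,2,3-tricarboxylate F2. HF·pyridine in THF should free the 2-oxo diester triethyl (1R)-1-[(2E)-1,6-dimethoxy-1,5,6-trioxohex-2-en-3-yl]-6,7-dimethoxy-1H-naphthalene-2,2,3-tricarboxylate F3. Catalytic p-TsOH in toluene at 80 °C should close the pyranone by enol transesterification with loss of methanol, giving 18.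

Step 9. Acyl–oxygen hydrolysis at the congested C2 esters may be slow and force long heating. Protonation of the decarboxylation enol on the face away from the C1 substituent would give the C2 epimer, which may not equilibrate in acid. Long heating may also erode C1 by acid-catalysed vinylogous enolisation of the pyranone. The fallback sets out from 20 as obtained (in admixture with its C2 epimer) and returns at 21; it moves the equilibration to the ester level. Trimethylsilyldiazomethane gives the triester dimethyl (1R)-1-[6-(methoxycarbonyl)-2-oxo-2H-pyran-4-yl]-6,7-dimethoxy-1,2-dihydronaphthalene-2,3-dicarboxylate (mixture at C2) F4. Catalytic DBU in toluene at rt should epimerise only the more acidic alpha-ester, allylic C2–H, giving the trans triester dimethyl (1R,2S)-1-[6-(methoxycarbonyl)-2-oxo-2H-pyran-4-yl]-6,7-dimethoxy-1,2-dihydronaphthalene-2,3-dicarboxylate F5. Excess BBr3 in CH2Cl2 (−78 °C → rt, then water) should then remove all five O-methyl groups, three ester and two ether, to give 21.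

Step 3. Protodeboronation of the heteroarylboronic acid may outrun insertion into the ortho-substituted cinnamate, or facial discrimination may be insufficient. The fallback sets out from 2 and returns at 6, using an oxazolidinone auxiliary in place of the catalyst. Magnesium in THF converts 2 into the Grignard reagent [2-(1,3-dioxolan-2-yl)-4,5-dimethoxyphenyl]magnesium bromide F6. Commercial (2E)-3-(furan-3-yl)prop-2-enoic acid is activated with pivaloyl chloride and Et3N as the mixed anhydride (2E)-3-(furan-3-yl)prop-2-enoic 2,2-dimethylpropanoic anhydride F7. With (4R)-4-phenyl-1,3-oxazolidin-2-one and LiCl this gives the imide (4R)-3-[(2E)-3-(furan-3-yl)prop-2-enoyl]-4-phenyl-1,3-oxazolidin-2-one F8. Addition of F6 with CuBr·SMe2 (THF, −40 °C) to the chelated s-cis imide, on the face opposite the phenyl group, should give the adduct (4R)-3-{(3S)-3-[2-(1,3-dioxolan-2-yl)-4,5-dimethoxyphenyl]-3-(furan-3-yl)propanoyl}-4-phenyl-1,3-oxazolidin-2-one F9. Ethanolysis with NaOEt in EtOH at 0 °C releases the auxiliary and gives 6.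

Further compounds
F1 | step 8 | triethyl (1S)-1-[(2Z)-4-methoxy-1,4-dioxobut-2-en-2-yl]-6,7-dimethoxy-1H-naphthalene-2,2,3-tricarboxylate | CCOC(=O)C1=Cc2cc(OC)c(OC)cc2[C@@H](C(=C/C(=O)OC)/C=O)C1(C(=O)OCC)C(=O)OCC
F2 | step 8 | triethyl (1R)-1-[(2Z)-5-[(tert-butyldimethylsilyl)oxy]-1,6-dimethoxy-1,6-dioxohexa-2,4-dien-3-yl]-6,7-dimethoxy-1H-naphthalene-2,2,3-tricarboxylate | CCOC(=O)C1=Cc2cc(OC)c(OC)cc2[C@@H](C(=C/C(=O)OC)/C=C(O[Si](C)(C)C(C)(C)C)C(=O)OC)C1(C(=O)OCC)C(=O)OCC
F3 | step 8 | triethyl (1R)-1-[(2E)-1,6-dimethoxy-1,5,6-trioxohex-2-en-3-yl]-6,7-dimethoxy-1H-naphthalene-2,2,3-tricarboxylate | CCOC(=O)C1=Cc2cc(OC)c(OC)cc2[C@@H](C(=C/C(=O)OC)/CC(=O)C(=O)OC)C1(C(=O)OCC)C(=O)OCC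
F4 | step 9 | dimethyl (1R)-1-[6-(methoxycarbonyl)-2-oxo-2H-pyran-4-yl]-6,7-dimethoxy-1,2-dihydronaphthalene-2,3-dicarboxylate (mixture at C2) | COC(=O)C1=Cc2cc(OC)c(OC)cc2[C@@H](c2cc(C(=O)OC)oc(=O)c2)C1C(=O)OC
F5 | step 9 | dimethyl (1R,2S)-1-[6-(methoxycarbonyl)-2-oxo-2H-pyran-4-yl]-6,7-dimethoxy-1,2-dihydronaphthalene-2,3-dicarboxylate | COC(=O)C1=Cc2cc(OC)c(OC)cc2[C@@H](c2cc(C(=O)OC)oc(=O)c2)[C@@H]1C(=O)OC
F6 | step 3 | [2-(1,3-dioxolan-2-yl)-4,5-dimethoxyphenyl]magnesium bromide | COc1cc([Mg]Br)c(cc1OC)C1OCCO1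
F7 | step 3 | (2E)-3-(furan-3-yl)prop-2-enoic 2,2-dimethylpropanoic anhydride | CC(C)(C)C(=O)OC(=O)/C=C/c1ccoc1
F8 | step 3 | (4R)-3-[(2E)-3-(furan-3-yl)prop-2-enoyl]-4-phenyl-1,3-oxazolidin-2-one | O=C(/C=C/c1ccoc1)N1C(=O)OC[C@H]1c1ccccc1
F9 | step 3 | (4R)-3-{(3S)-3-[2-(1,3-dioxolan-2-yl)-4,5-dimethoxyphenyl]-3-(furan-3-yl)propanoyl}-4-phenyl-1,3-oxazolidin-2-one | COc1cc(C2OCCO2)c(cc1OC)[C@@H](c1ccoc1)CC(=O)N1C(=O)OC[C@H]1c1ccccc1
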